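The carotenoid is cut at C11=C12 and C11'=C12' into the C10 dialdehyde and two C15 phosphonium salts, both made from one enantiopure (5R,6S)-5,6-epoxy dienoate. The dihydrofuran ring (O, C5', C6', C7', C8') is the 1,3-transposed form of that vinyl oxirane. In the key step a copper catalyst moves the oxygen from C6' to C8' on the same face of the C6'–C7'–C8' allyl unit. This expands the oxirane to the dihydrofuran, creates C6'=C7' and transfers the 6S/7E information to 8'R, while C5' stays R. The same epoxide gives the cis-5,6-diol end by palladium/CO2 carbonate formation with retention.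

Key step: step 5

Remark on the chemistry: carotenoid numbering is used for locants (ring C1–C6, chain C7–C15). In the C15 building blocks the locants carry no primes; in the C25 and C40 compounds the dihydrofuran half carries primes. All chain double bonds of the target are E. Compounds 1, 5 and 15 are taken as commercial.

Step 1
Reactants: 1 β-cyclocitral (2,6,6-trimethylcyclohex-1-ene-1-carbaldehyde)
Product: 2 β-cyclogeraniol ((2,6,6-trimethylcyclohex-1-en-1-yl)methanol)
Conditions: NaBH4, MeOH, 0 °C
Reagents that add atoms: none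
Why: Borohydride 1,2-reduction of the hindered enal gives the allylic alcohol needed for a hydroxyl-directed epoxidation; no stereocenter is formed.

Step 2
Reactants: 2 β-cyclogeraniol
Product: 3 [(1R,6R)-2,2,6-trimethyl-7-oxabicyclo[4.1.0]heptan-1-yl]methanol
Conditions: Ti(OiPr)4 (10 mol%), D-(−)-diethyl tartrate [(2S,3S), 12 mol%], t-BuOOH, 4 Å molecular sieves, CH2Cl2, −20 °C
Reagents that add atoms: tert-butyl hydroperoxide, CC(C)(C)OO
Why: Sharpless asymmetric epoxidation of the tetrasubstituted allylic alcohol, in which the titanium complex of the (2S,3S)-tartrate delivers the peroxide oxygen through the coordinated hydroxymethyl group to the face of C5=C6 that should give the (1R,6R) epoxy alcohol, so C5 (R) and C6 of both end groups are set here by the reagent.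

Step 3
Reactants: 3 epoxy alcohol
Product: 4 (1S,6R)-2,2,6-trimethyl-7-oxabicyclo[4.1.0]heptane-1-carbaldehyde
Conditions: n-Pr4N[RuO4] (5 mol%), N-methylmorpholine N-oxide, 4 Å molecular sieves, CH2Cl2, rt
Reagents that add atoms: none
Why: Ley–Griffith oxidation of the primary alcohol under neutral conditions gives the aldehyde, which has no α-hydrogen, so the oxirane and both stereocenters are not at risk.

Step 4
Reactants: 4 epoxy aldehyde; 5 triethyl 3-methyl-4-phosphonocrotonate (ethyl (2E)-4-(diethoxyphosphoryl)-3-methylbut-2-enoate)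
Product: 6 ethyl (2E,4E)-3-methyl-5-[(1S,6R)-2,2,6-trimethyl-7-oxabicyclo[4.1.0]heptan-1-yl]penta-2,4-dienoate
Conditions: NaH, THF, 0 °C → rt; chromatography
Reagents that add atoms: none
Why: Horner–Wadsworth–Emmons olefination with the stabilised vinylogous phosphonate anion should form C7=C8 with E geometry and bring in C8–C11 with the 9E bond, any 9Z isomer being removed by chromatography, and no stereocenter is touched.

Step 5
Reactants: 6 epoxy dienoate
Product: 7 ethyl (2E)-3-[(2R,7aR)-4,4,7a-trimethyl-2,4,5,6,7,7a-hexahydro-1-benzofuran-2-yl]but-2-enoate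
Conditions: Cu(CF3COCHCOCF3)2 (copper bis(hexafluoroacetylacetonate), 5 mol%), toluene, 110 °C, sealed tube
Reagents that add atoms: none
Why: The copper catalyst (divalent as charged, reduced in situ to the active monovalent copper) engages the vinyl oxirane, the tertiary allylic C6–O bond breaks and the oxygen, which stays bound to C5, is delivered to C8 on the same face of the C6–C7–C8 allyl unit (net syn-SN2', a formal 1,3-oxygen shift), so the three-membered ring O–C5–C6 becomes the five-membered ring O–C5–C6=C7–C8. The closest known reaction type is the copper-catalysed ring expansion of vinyl oxiranes to 2,5-dihydrofurans, with the acid-induced 5,6-epoxide to 5,8-furanoid rearrangement of carotenoid end groups as the substrate-specific analogue. The only ring closed is the dihydrofuran, by O–C8 bond formation that is formally 5-endo on C7=C8 but in effect the collapse of the C5 alkoxide onto the terminus of a copper-bound allyl fragment. The single new stereocenter C8 is controlled by the configuration of C6 (the face from which the oxygen departs) together with the 7E geometry: suprafacial transfer should convert 6S,7E into 8R, while C5 (R) is never touched and C6 becomes sp2. The step needs C6–O and not C5–O cleavage, which the allylic position of C6 secures, O-attack at C8 and not at C10, which the 7E geometry secures, and transfer without a freely rotating allyl cation or a semipinacol ring contraction, which the electron-poor dienoate and the non-protic, weakly Lewis-acidic catalyst should secure.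

Step 6
Reactants: 7 furanoid ester
Product: 8 (2E)-3-[(2R,7aR)-4,4,7a-trimethyl-2,4,5,6,7,7a-hexahydro-1-benzofuran-2-yl]but-2-en-1-ol
Conditions: i-Bu2AlH, CH2Cl2, −78 °C; aq. KNaC4H4O6 work-up
Reagents that add atoms: none
Why: Diisobutylaluminium hydride 1,2-reduction of the enoate at low temperature gives the allylic alcohol under non-acidic conditions that leave the acid-labile allylic ether at C8 and both stereocenters untouched.

Step 7
Reactants: 8 furanoid allylic alcohol
Product: 10 [(2E)-3-[(2R,7aR)-4,4,7a-trimethyl-2,4,5,6,7,7a-hexahydro-1-benzofuran-2-yl]but-2-en-1-yl]triphenylphosphonium bromide, via furanoid allylic bromide 9 (not isolated)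
Conditions: CBr4, PPh3, CH2Cl2, 0 °C; then PPh3, rt
Reagents that add atoms: carbon tetrabromide, BrC(Br)(Br)Br; triphenylphosphine, c1ccc(cc1)P(c1ccccc1)c1ccccc1
Why: Appel bromination of the primary allylic alcohol followed by SN2 quaternisation with triphenylphosphine gives the Wittig salt without the protic acid that would ionise the doubly allylic C8–O bond.

Step 8
Reactants: 6 epoxy dienoate
Product: 11 ethyl (2E,4E)-3-methyl-5-[(3aS,7aR)-4,4,7a-trimethyl-2-oxohexahydro-1,3-benzodioxol-3a-yl]penta-2,4-dienoate (cis-fused cyclic carbonate)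
Conditions: Pd(OAc)2 (5 mol%), P(OiPr)3 (30 mol%), n-BuLi (10 mol%), CO2 (1 atm), THF, rt
Reagents that add atoms: carbon dioxide, O=C=O
Why: Palladium-catalysed CO2 insertion into a vinyl oxirane, in which zerovalent palladium ionises the allylic C6–O bond with inversion, the C5 alkoxide captures CO2, and the carbonate oxygen, held on the original face by C5, closes the five-membered ring at C6 with a second inversion, so C6 keeps its oxygen on the same face (6S) and the cis-fused carbonate of the cis-diol should result.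

Step 9
Reactants: 11 cyclic carbonate ester
Product: 12 (2E,4E)-5-[(1S,2R)-1,2-dihydroxy-2,6,6-trimethylcyclohexyl]-3-methylpenta-2,4-dien-1-ol
Conditions: LiAlH4, THF, 0 °C → rt; aq. NaOH work-up
Reagents that add atoms: none
Why: Hydride reduction with LiAlH4 converts the enoate into the allylic alcohol and cleaves the cyclic carbonate to the free cis-diol in one operation without touching either stereocenter.

Step 10
Reactants: 12 triol
Product: 14 [(2E,4E)-5-[(1S,2R)-1,2-dihydroxy-2,6,6-trimethylcyclohexyl]-3-methylpenta-2,4-dien-1-yl]triphenylphosphonium bromide, via diol allylic bromide 13 (not isolated)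
Conditions: CBr4, PPh3, CH2Cl2, 0 °C; then PPh3, rt
Reagents that add atoms: carbon tetrabromide, BrC(Br)(Br)Br; triphenylphosphine, c1ccc(cc1)P(c1ccccc1)c1ccccc1
Why: Appel bromination is selective for the primary allylic hydroxyl over the two hindered tertiary hydroxyls and, unlike a protic phosphonium-forming reagent, does not ionise the tertiary allylic C6–OH, after which SN2 quaternisation gives the salt.

Step 11
Reactants: 14 diol C15 phosphonium bromide; 15 (2E,4E,6E)-2,7-dimethylocta-2,4,6-trienedial (2.5 equiv)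
Product: 17 (5R,6S)-5,6-dihydroxy-5,6-dihydro-12'-apo-β-caroten-12'-al (all-E), via 11Z isomer 16 (not isolated)
Conditions: NaOMe, MeOH/CH2Cl2, 0 °C → rt (ylide added slowly to excess 15); then EtOAc, reflux, dark, argon
Reagents that add atoms: none
Why: Wittig olefination of the symmetrical dialdehyde used in excess should stop at the mono-adduct because the product aldehyde is the less electrophilic vinylogue, and the hindered 11Z isomer should relax thermally to 11E, no stereocenter being touched.

Step 12
Reactants: 10 furanoid C15 phosphonium bromide; 17 C25 diol apo-aldehyde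
Product: 19 (5R,6S,5'R,8'R)-5',8'-epoxy-5,6,5',8'-tetrahydro-β,β-carotene-5,6-diol (all-E, target), via 11'Z isomer 18 (not isolated)
Conditions: NaOMe, MeOH/CH2Cl2, 0 °C → rt; then EtOAc/heptane, reflux, dark, argon; crystallisation
Reagents that add atoms: none
Why: The second Wittig olefination joins the halves at C11'=C12' through a γ-alkoxy allylic ylide of the kind that tolerates Wittig conditions, and the 11'Z isomer should isomerise thermally to the all-E target without touching C5, C6, C5' or C8'.

Compound list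
1 | β-cyclocitral (2,6,6-trimethylcyclohex-1-ene-1-carbaldehyde) | CC1=C(C=O)C(C)(C)CCC1 | starting material
2 | β-cyclogeraniol ((2,6,6-trimethylcyclohex-1-en-1-yl)methanol) | CC1=C(CO)C(C)(C)CCC1 | intermediate
3 | [(1R,6R)-2,2,6-trimethyl-7-oxabicyclo[4.1.0]heptan-1-yl]methanol | OC[C@@]12O[C@]1(C)CCCC2(C)C | intermediate
4 | (1S,6R)-2,2,6-trimethyl-7-oxabicyclo[4.1.0]heptane-1-carbaldehyde | O=C[C@@]12O[C@]1(C)CCCC2(C)C | intermediate
5 | triethyl 3-methyl-4-phosphonocrotonate (ethyl (2E)-4-(diethoxyphosphoryl)-3-methylbut-2-enoate) | CCOC(=O)/C=C(\C)CP(=O)(OCC)OCC | starting material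
6 | ethyl (2E,4E)-3-methyl-5-[(1S,6R)-2,2,6-trimethyl-7-oxabicyclo[4.1.0]heptan-1-yl]penta-2,4-dienoate | CCOC(=O)/C=C(C)/C=C/[C@@]12O[C@]1(C)CCCC2(C)C | intermediate
7 | ethyl (2E)-3-[(2R,7aR)-4,4,7a-trimethyl-2,4,5,6,7,7a-hexahydro-1-benzofuran-2-yl]but-2-enoate | CCOC(=O)/C=C(\C)[C@H]1C=C2C(C)(C)CCC[C@@]2(C)O1 | intermediate
8 | (2E)-3-[(2R,7aR)-4,4,7a-trimethyl-2,4,5,6,7,7a-hexahydro-1-benzofuran-2-yl]but-2-en-1-ol | OC/C=C(\C)[C@H]1C=C2C(C)(C)CCC[C@@]2(C)O1 | intermediate
9 | (2R,7aR)-2-[(2E)-4-bromobut-2-en-2-yl]-4,4,7a-trimethyl-2,4,5,6,7,7a-hexahydro-1-benzofuran | BrC/C=C(\C)[C@H]1C=C2C(C)(C)CCC[C@@]2(C)O1 | intermediate (not isolated)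
10 | [(2E)-3-[(2R,7aR)-4,4,7a-trimethyl-2,4,5,6,7,7a-hexahydro-1-benzofuran-2-yl]but-2-en-1-yl]triphenylphosphonium bromide | [Br-].C(/C=C(\C)[C@H]1C=C2C(C)(C)CCC[C@@]2(C)O1)[P+](c1ccccc1)(c1ccccc1)c1ccccc1 | intermediate
11 | ethyl (2E,4E)-3-methyl-5-[(3aS,7aR)-4,4,7a-trimethyl-2-oxohexahydro-1,3-benzodioxol-3a-yl]penta-2,4-dienoate | CCOC(=O)/C=C(C)/C=C/[C@@]12OC(=O)O[C@]1(C)CCCC2(C)C | intermediate
12 | (2E,4E)-5-[(1S,2R)-1,2-dihydroxy-2,6,6-trimethylcyclohexyl]-3-methylpenta-2,4-dien-1-ol | OC/C=C(C)/C=C/[C@]1(O)C(C)(C)CCC[C@@]1(C)O | intermediate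
13 | (1S,2R)-1-[(1E,3E)-5-bromo-3-methylpenta-1,3-dien-1-yl]-2,6,6-trimethylcyclohexane-1,2-diol | BrC/C=C(C)/C=C/[C@]1(O)C(C)(C)CCC[C@@]1(C)O | intermediate (not isolated)
14 | [(2E,4E)-5-[(1S,2R)-1,2-dihydroxy-2,6,6-trimethylcyclohexyl]-3-methylpenta-2,4-dien-1-yl]triphenylphosphonium bromide | [Br-].C(/C=C(C)/C=C/[C@]1(O)C(C)(C)CCC[C@@]1(C)O)[P+](c1ccccc1)(c1ccccc1)c1ccccc1 | intermediate
15 | (2E,4E,6E)-2,7-dimethylocta-2,4,6-trienedial (C10 dialdehyde) | O=C/C(C)=C/C=C/C=C(\C)C=O | starting material
16 | (11Z)-(5R,6S)-5,6-dihydroxy-5,6-dihydro-12'-apo-β-caroten-12'-al | CC(/C=C\C=C(C)\C=C\[C@]1(O)C(C)(C)CCC[C@@]1(C)O)=C\C=C\C=C(C)\C=O | intermediate (not isolated)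
17 | (all-E)-(5R,6S)-5,6-dihydroxy-5,6-dihydro-12'-apo-β-caroten-12'-al | CC(/C=C/C=C(C)/C=C/[C@]1(O)C(C)(C)CCC[C@@]1(C)O)=C\C=C\C=C(C)\C=O | intermediate
18 | (11'Z)-(5R,6S,5'R,8'R)-5',8'-epoxy-5,6,5',8'-tetrahydro-β,β-carotene-5,6-diol | CC(/C=C/C=C(C)/C=C/[C@]1(O)C(C)(C)CCC[C@@]1(C)O)=C\C=C\C=C(C)\C=C/C=C(\C)[C@H]1C=C2C(C)(C)CCC[C@@]2(C)O1 | intermediate (not isolated)
19 | (all-E)-(5R,6S,5'R,8'R)-5',8'-epoxy-5,6,5',8'-tetrahydro-β,β-carotene-5,6-diol | CC(/C=C/C=C(C)/C=C/[C@]1(O)C(C)(C)CCC[C@@]1(C)O)=C\C=C\C=C(C)\C=C\C=C(/C)[C@H]1C=C2C(C)(C)CCC[C@@]2(C)O1 | target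

Total step count: 12
Longest linear sequence: 9 steps (steps 1, 2, 3, 4, 8, 9, 10, 11, 12)

Steps most likely to fail

1. Step 5. The oxygen transfer may lose its stereospecificity at C8 if the C6–O bond ionises to an allyl cation that rotates before ring closure. The tetrasubstituted oxirane may instead undergo a semipinacol ring contraction, or the electron-poor dienoate may not turn over at all. Fallback: the fallback sets out from 6, which is reduced with i-Bu2AlH (CH2Cl2, −78 °C) to (2E,4E)-3-methyl-5-[(1S,6R)-2,2,6-trimethyl-7-oxabicyclo[4.1.0]heptan-1-yl]penta-2,4-dien-1-ol F1. The electron-richer dienol is then exposed to a catalytic amount of camphorsulfonic acid (CH2Cl2, 0 °C), the classical Brønsted-acid 5,6-epoxide to 5,8-furanoid rearrangement through the allyl cation. This expands the same oxirane to the same dihydrofuran without stereocontrol at C8 and should give 8 together with its C8 epimer, (2E)-3-[(2S,7aR)-4,4,7a-trimethyl-2,4,5,6,7,7a-hexahydro-1-benzofuran-2-yl]but-2-en-1-ol F2. The two diastereomers are separated by chromatography on base-washed silica, and the route is rejoined at 8.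

2. Step 8. Ionisation and carbonate capture at the fully substituted C6, which is flanked by the quaternary C1, may be too slow, so that the catalyst decomposes or the alkoxide is diverted to other positions of the allyl system. Fallback: the fallback sets out from 4 and takes C5 (R) from the same epoxidation. A Wharton transposition (N2H4·H2O, cat. AcOH, MeOH, 0 °C → rt) should give (R)-1,3,3-trimethyl-2-methylidenecyclohexan-1-ol F3. Ozonolysis (O3, CH2Cl2, −78 °C; Me2S) gives (R)-2-hydroxy-2,6,6-trimethylcyclohexan-1-one F4, which is silylated with 1-(trimethylsilyl)imidazole to its trimethylsilyl ether F5. The dilithio derivative of commercial (E)-3-methylpent-2-en-4-yn-1-ol F6 (n-BuLi, 2 equiv, THF, −78 °C) is added to the ketone. The chair with the silyloxy group axial avoids a syn-diaxial methyl/methyl contact, and attack anti to that axial C–O bond should give the cis-diol precursor (2E)-5-[(1R,2R)-1-hydroxy-2,6,6-trimethyl-2-[(trimethylsilyl)oxy]cyclohexyl]-3-methylpent-2-en-4-yn-1-ol F7. LiAlH4 (THF, reflux) trans-reduces the propargylic alkyne to the 7E alkene and K2CO3/MeOH removes the silyl group, which rejoins the route at 12.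

3. Step 12. The ylide of 10 may undergo vinylogous β-elimination of the C8' alkoxide, which opens the dihydrofuran, before it meets the poorly electrophilic polyenal. The new double bond may also form with insufficient E selectivity. Fallback: the polarity of the union is reversed, setting out from 8 and 17. MnO2 (CH2Cl2, rt) oxidises 8 to (2E)-3-[(2R,7aR)-4,4,7a-trimethyl-2,4,5,6,7,7a-hexahydro-1-benzofuran-2-yl]but-2-enal F8. NaBH4 (MeOH, 0 °C) reduces 17 to (5R,6S)-5,6-dihydro-12'-apo-β-carotene-5,6,12'-triol F9, which is converted by CBr4/PPh3 through the 12'-bromide F10 and then by more PPh3 into the C25 triphenylphosphonium bromide F11. Wittig reaction of F11 with F8 (NaOMe, MeOH/CH2Cl2, 0 °C; then reflux in EtOAc) forms the same C11'=C12' bond with the carbanion on the polyene fragment, far from the dihydrofuran, and returns through 18 to 19.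

Further compounds
F1 | step 5 | (2E,4E)-3-methyl-5-[(1S,6R)-2,2,6-trimethyl-7-oxabicyclo[4.1.0]heptan-1-yl]penta-2,4-dien-1-ol | OC/C=C(C)/C=C/[C@@]12O[C@]1(C)CCCC2(C)C
F2 | step 5 | (2E)-3-[(2S,7aR)-4,4,7a-trimethyl-2,4,5,6,7,7a-hexahydro-1-benzofuran-2-yl]but-2-en-1-ol | OC/C=C(\C)[C@@H]1C=C2C(C)(C)CCC[C@@]2(C)O1
F3 | step 8 | (R)-1,3,3-trimethyl-2-methylidenecyclohexan-1-ol | C[C@@]1(O)CCCC(C)(C)C1=C
F4 | step 8 | (R)-2-hydroxy-2,6,6-trimethylcyclohexan-1-one | C[C@@]1(O)CCCC(C)(C)C1=O
F5 | step 8 | (R)-2-hydroxy-2,6,6-trimethylcyclohexan-1-one trimethylsilyl ether | C[C@@]1(O[Si](C)(C)C)CCCC(C)(C)C1=O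
F6 | step 8 | (E)-3-methylpent-2-en-4-yn-1-ol | OC/C=C(C)/C#C
F7 | step 8 | (2E)-5-[(1R,2R)-1-hydroxy-2,6,6-trimethyl-2-[(trimethylsilyl)oxy]cyclohexyl]-3-methylpent-2-en-4-yn-1-ol | OC/C=C(C)/C#C[C@]1(O)C(C)(C)CCC[C@@]1(C)O[Si](C)(C)C
F8 | step 12 | (2E)-3-[(2R,7aR)-4,4,7a-trimethyl-2,4,5,6,7,7a-hexahydro-1-benzofuran-2-yl]but-2-enal | O=C/C=C(\C)[C@H]1C=C2C(C)(C)CCC[C@@]2(C)O1
F9 | step 12 | (all-E)-(5R,6S)-5,6-dihydro-12'-apo-β-carotene-5,6,12'-triol | CC(/C=C/C=C(C)/C=C/[C@]1(O)C(C)(C)CCC[C@@]1(C)O)=C\C=C\C=C(C)\CO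
F10 | step 12 | (all-E)-(5R,6S)-12'-bromo-5,6-dihydro-12'-apo-β-carotene-5,6-diol | CC(/C=C/C=C(C)/C=C/[C@]1(O)C(C)(C)CCC[C@@]1(C)O)=C\C=C\C=C(C)\CBr
F11 | step 12 | [(all-E)-(5R,6S)-5,6-dihydroxy-5,6-dihydro-12'-apo-β-caroten-12'-yl]triphenylphosphonium bromide | [Br-].CC(/C=C/C=C(C)/C=C/[C@]1(O)C(C)(C)CCC[C@@]1(C)O)=C\C=C\C=C(C)\C[P+](c1ccccc1)(c1ccccc1)c1ccccc1
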